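A ratio carries this problem: the E that ends in J over the E that ends in Z, divided by the molar charge of E. Call it the split, a selectivity factor.

| flask | E | D | remark | time |
|---|---|---|---|---|
| north-west | 0.067 M | 11 mM (held) | run made earlier |  |
| west | 0.15 M | 11 mM (held) | run made earlier |  |
| Tuesday's | 0.10 M | 11 mM (held) |  | 1.5 h |
| Sunday's | 0.10 M | 11 mM (held) |  | 5.0 h |

| run | time / min | Z / % | Q / % | E / % |
|---|---|---|---|---|
| north-west | 8.00 | 5.3 | 0 | 83.4 |
| north-west | 15.0 | 13.8 | 0 | 71.1 |
| north-west | 25.0 | 21.3 | 0.3 | 56.9 |
| north-west | 50.0 | 40.6 | 1.2 | 28.3 |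
| north-west | 90.0 | 56.7 | 1.0 | 9.8 |
| west | 20.0 | 10.1 | 0 | 49.9 |
| west | 40.0 | 20.1 | 0 | 30.3 |
| west | 50.0 | 23.5 | 0 | 23.1 |
| west | 80.0 | 32.3 | 0.6 | 11.2 |
| west | 90.0 | 36.0 | 0 | 10.2 |

(each reading ± 1 percentage point)

- percent here means E units held: one J counts as two
- at the start none of X is dissolved
- the numbers in the tables scatter with a standard deviation of 1 percentage point
- what may be going on: E + X -> Z; E + 2 X -> Q; D <-> X; 2 E -> J

- which of these there is most of at the end, counted by the E in it, Tuesday's (Z / E / Q)
- which of these there is most of at the end, counted by the E in it, Sunday's (Z / E / Q)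
- final amount of the leader among these, as a percentage of the E charged, in Tuesday's
- final amount of the leader among these, as a percentage of the E charged, in Sunday's

Build the flask up. With E + X → Z on its own, every E charged ends as Z. Now add two E → J. At a given [X] that step slows as [E] squared and the Z step as [E], so J over Z should grow with the charge, and dividing by the charge ought to leave one number.

First round: at the last readings, count what is neither E nor Z as J. North-west gives 8.82 L mol⁻¹ and west 9.96 L mol⁻¹, which sit apart. Second round: put that answer back. The E still there is dilute and the J step goes as [E] squared, so hand it to Z. Now north-west gives 7.52 L mol⁻¹ and west 7.76 L mol⁻¹, a narrower gap. The mean split read off these runs, J over Z per molar charge, is 7.64 L mol⁻¹. If Sunday's E reacts to the end, its Z is 56.7%.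

Then the rest, D ↔ X among it, and for the timing I borrow from the readings: at 90.0 min the north-west and west runs hold 9.8% and 10.2% of E despite their different charges, and Tuesday's stops then. Taking off their mean, 10.0%, leaves Tuesday's Z at 46.7%. Q stays inside the rest, its highest reading being 1.2%.

The forecast names Z in Tuesday's and Z in Sunday's, with 46% and 56%, reached by stepwise integration and holding that “dimerisation to J is important”. My figures stand 0.70 percentage points and 0.70 points above it.

The flask gives Z in Tuesday's at 45.7% and Z in Sunday's at 54.4%, so the forecast stands.

    E + X → Z (k = 0.0560 L mol⁻¹ s⁻¹)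
    E + 2 X → Q (k = 0.160 L² mol⁻² s⁻¹)
    D ⇌ X, rate k3*(csat - [X]) (kL = 0.00170 s⁻¹)
    2 E → J (k = 0.00200 L mol⁻¹ s⁻¹)

The turning of two E into J is the main reason Sunday's Z stops at 54.4%: the same flask without that step reaches 98.6%. The carried split of 7.64 L mol⁻¹, itself read off scattered readings, put Sunday's Z at 56.7%, which stands 2.3 points above the flask. Try a further flask like Sunday's with 0.060 M of E: the split gives Z at 68.6%, and the flask gives 68.6%.

Readings and results are calculated with made-up constants; scatter was added.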